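## The problem

Compound 20 is a 2-aryl-3-(hydroxymethyl)-2,3-dihydrobenzofuran. Ring A (the benzo ring, with OMe at C7 and the (E)-acrylic acid at C5) is fused at C3a/C7a to the oxygen ring O1–C2–C3; ring B (4-hydroxy-3,5-dimethoxyphenyl) sits on C2 and a single carbon, CH2OH, on C3. The only stereocentres are C2 (S) and C3 (R), adjacent and trans. They are not equal partners: C2 is a benzylic ether carbon para to an oxygen of ring B and can be re-equilibrated by reversible opening of the C2–O1 bond, with the trans ring as the sink, whereas C3 has no such path. C3 can therefore control C2 but not the reverse, and the absolute configuration at C3 is the real task. The fragile groups are the free electron-rich phenol of ring B (oxidants), the doubly activated C2–O1 bond (strong acid, hydrogenolysis), the acrylic acid double bond (ozone, hydride, hydrogenation), and any carbonyl placed on the C3 carbon, which makes C3–H acidic and O1 a β-leaving group. The enabling feature is that C2 and C3 are the two carbons of the C2=C3 enol-ether bond of a benzofuran: O1 makes C2–H the acidic site and C3 the nucleophilic site, and the trans arrangement of the C2 aryl group and the C3 carbon is what an anti addition across that bond delivers. Because C3 carries only one carbon, a larger carbon electrophile placed there must be cut back afterwards.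

## Retrosynthesis

**20 to 18.** The Cα=Cβ bond of the acrylic acid is cut by a Knoevenagel–Doebner transform, leaving aldehyde 18. The alkene would not survive the ozone and hydride used earlier, so it is made last. The Doebner variant gives the free acid directly, and a halide handle for a Heck reaction would not tolerate the lithiation of the key step. The forward reaction must tolerate a free phenol and a primary alcohol.

**18 to 17.** No skeletal bond is cut; the ring-B phenol and the C5 aldehyde are masked as a methoxymethyl ether and a dimethyl acetal in 17. Both are acetals, so one aqueous acid operation removes them. A benzyl ether on ring B was rejected because its hydrogenolysis would take place next to the benzylic C2–O1 bond and cost a step. The forward step only asks that the ring, if it opens at C2–O1, recloses trans, which C3 ensures.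

**17 to 15 to 14.** The CH2OH carbon is traced to the allylic CH2 of a C3 allyl group in 14. One alkene shift gives propenyl compound 15, and cleavage of its double bond with reduction in the same flask gives 17 through aldehyde 16. An allyl group is chosen because the allyl–palladium cation is the soft carbon electrophile with the best record in the key reaction type; a one-carbon electrophile has no comparable asymmetric version. The isomerisation must stop after one shift, and 16 must never be isolated.

**14 to 13.** The C2–H bond is traced to a C2–B bond in boronic ester 13, to be replaced with retention. Boron cis to the allyl group then becomes hydrogen cis to it, leaving aryl and allyl trans. The C–B bond is the price of the key step and is removed at once.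

**13 to 6, 9 and 10 (key disconnection).** The C2–aryl and C3–allyl bonds are cut together across the former C2=C3 bond, giving benzofuran 6, aryl boronic ester 9 and allyl acetate 10, joined through 2-lithiobenzofuran 11 and boronate complex 12. The neighbouring cuts, O1–C2 or C3–C3a, each need an enantiopure open-chain or ring-expanded precursor. This cut sets both stereocentres in one catalytic step from two flat, achiral fragments. The forward reaction needs attack of the allyl–palladium electrophile at C3, an anti 1,2-shift of the aryl group from boron to C2, and face selection at C3 by a chiral bisphosphine.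

**6 to 1 and 2.** The furan ring is cut at O1–C2 and C3–C3a. Acetal 6 comes from aldehyde 5, which comes from 2-silylbenzofuran 4, made by Sonogashira coupling and cyclisation of 5-iodovanillin 1 with trimethylsilylacetylene 2 through alkynylphenol 3. This places OMe at C7 and the aldehyde at C5 with no regiochemical question.

**9 to 7.** The C–B bond of 9 is cut to aryl bromide 8 (Miyaura borylation), the methoxymethyl ether of commercial 4-bromo-2,6-dimethoxyphenol 7.

## Roads not taken

**Alternative 1:** The cut is the O1–C2 bond. In the forward step Ag2O oxidises the ring-B phenol of diarylpropanol A2 to its para-quinone methide, and the ring-A phenol adds to the exocyclic carbon, closing the ring to methyl ester A1. Saponification would finish the synthesis.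
- **Merits:** the closure mimics the biosynthesis, the ring-B phenol is the trigger and needs no protection, the acrylate is already in place, and trans selectivity follows from the same preference that governs the target. In these respects it is the better plan.
- **Weak points:** the stereochemical problem is only moved, since C3 of A2 must be made as a single enantiomer in an open chain with two phenols and an acrylate on board. Ag2O must pick the ring-B phenol over the ring-A phenol, which is itself a ferulate-type phenol prone to one-electron oxidation and radical coupling. The quinone methide can also tautomerise at the adjacent C–H or be captured by water.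
- **Comparison:** the chosen plan offers convergence (fragments of three and two steps), both stereocentres from one catalytic step, and no oxidant in the presence of two phenols.

**Alternative 2:** The same two bonds across C2=C3 are formed in two separate events. 5-Bromo-7-methoxybenzofuran A4 and ethyl diazoacetate A5 react under CuOTf and a chiral bis(oxazoline); the monovalent-copper carbene adds across C2=C3 to give cyclopropane A3. Acid-induced opening of the donor–acceptor cyclopropane and attack of an aryl nucleophile at C2, anti to the C3 side chain, would follow.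
- **Merits:** the enantio-determining step, copper-carbene cyclopropanation of a furan-type double bond, has closer precedent than the key step chosen here. The bromide would also allow a late Heck reaction that gives the acid directly. Both points favour this alternative.
- **Weak points:** opening of A3 gives a C2 oxocarbenium ion with C3–H next to it, and loss of that proton restores the aromatic benzofuran, in competition with arylation. The intermolecular trans-selective arylation is itself unproven. After opening, C3 would carry a two-carbon ester chain whose carboxyl carbon must be excised and replaced by oxygen, which costs more than the two-step trimming of an allyl group.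
- **Comparison:** the chosen plan fuses the two events into one concerted anti addition in which C2 becomes fully substituted as C3 is alkylated, so re-aromatisation is not open.

**Alternative 3:** The cut is the C3–C3a bond, by ring contraction. (S)-Flavanone A7 is treated with PhI(OAc)2 and catalytic H2SO4 in MeOH/HC(OMe)3. Trivalent iodine adds at C3 of the enol ether, ring carbon C4a shifts from the carbonyl carbon to C3, and the old carbonyl carbon leaves as the methyl ester of trans product A6.
- **Merits:** C3 arrives with exactly one carbon at the ester level, so hydride reduction gives CH2OH with no trimming. Here it is better than the chosen plan. The contraction is a known reaction type.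
- **Weak points:** the stereochemical information sits at C2 of A7, the labile centre, which can racemise in H2SO4 through retro-oxa-Michael opening to the chalcone. C3, which cannot be repaired later, is set only relative to C2. Electron-rich ring B, even as its pivalate, may compete as the migrating group or be oxidised by trivalent iodine. Enantiopure A7 needs its own asymmetric synthesis, and the bromide still needs a Heck reaction.
- **Comparison:** the chosen plan fixes C3 directly by the catalyst under non-acidic conditions and is more convergent.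

Key step: step 6

Assumption: the enantiomer of H8-BINAP is chosen to direct the allyl group to the C3 face that leads to (2S,3S)-13.

## Route

Step 1
Reactants: 1 5-iodovanillin (4-hydroxy-3-iodo-5-methoxybenzaldehyde); 2 trimethylsilylacetylene
Product: 4 7-methoxy-2-(trimethylsilyl)-1-benzofuran-5-carbaldehyde, via alkynylphenol 3 (not isolated)
Conditions: PdCl2(PPh3)2 (2 mol%), CuI (4 mol%), Et3N, DMF, 60 °C
Reagents that add atoms: none
Why: Sonogashira coupling gives alkynylphenol 3, whose acidic phenol (para to the aldehyde) adds to the metal-activated alkyne in a 5-endo-dig heteroannulation; the silyl group keeps the alkyne monofunctional and ends on C2.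

Step 2
Reactants: 4 7-methoxy-2-(trimethylsilyl)-1-benzofuran-5-carbaldehyde
Product: 5 7-methoxy-1-benzofuran-5-carbaldehyde
Conditions: Bu4NF, THF, 0 °C to rt
Reagents that add atoms: none
Why: Fluoride-mediated protodesilylation of a 2-silylbenzofuran; any uncyclised 3 carried over is desilylated and cyclised under the same conditions.

Step 3
Reactants: 5 7-methoxy-1-benzofuran-5-carbaldehyde
Product: 6 5-(dimethoxymethyl)-7-methoxy-1-benzofuran
Conditions: HC(OMe)3, MeOH, p-TsOH (cat.), rt; Et3N quench
Reagents that add atoms: trimethyl orthoformate, COC(OC)OC; methanol, CO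
Why: Acid-catalysed acetalisation with the orthoformate as water scavenger; the dimethyl acetal is inert to n-BuLi, fluoride, RuHCl(CO)(PPh3)3, ozone and NaBH4 and is cleaved at the end together with the phenol protecting group.

Step 4
Reactants: 7 4-bromo-2,6-dimethoxyphenol
Product: 8 5-bromo-1,3-dimethoxy-2-(methoxymethoxy)benzene
Conditions: MOMCl, i-Pr2NEt, CH2Cl2, 0 °C to rt
Reagents that add atoms: chloromethyl methyl ether, COCCl
Why: O-alkylation of the phenol to its methoxymethyl ether, which survives organolithium, zerovalent palladium, fluoride, ozone and hydride and is removed by the same acid as the acetal, so no hydrogenolysis is needed next to the C2–O1 bond.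

Step 5
Reactants: 8 5-bromo-1,3-dimethoxy-2-(methoxymethoxy)benzene
Product: 9 2-[3,5-dimethoxy-4-(methoxymethoxy)phenyl]-4,4,5,5-tetramethyl-1,3,2-dioxaborolane
Conditions: B2pin2, Pd(dppf)Cl2 (3 mol%), KOAc, 1,4-dioxane, 90 °C
Reagents that add atoms: bis(pinacolato)diboron, CC1(C)OB(OC1(C)C)B1OC(C)(C)C(C)(C)O1
Why: Miyaura borylation of an aryl bromide; KOAc is too weak a base to promote Suzuki coupling of the product.

Step 6
Reactants: 6 5-(dimethoxymethyl)-7-methoxy-1-benzofuran; 9 2-[3,5-dimethoxy-4-(methoxymethoxy)phenyl]-4,4,5,5-tetramethyl-1,3,2-dioxaborolane; 10 allyl acetate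
Product: 13 2-{(2S,3S)-5-(dimethoxymethyl)-2-[3,5-dimethoxy-4-(methoxymethoxy)phenyl]-7-methoxy-3-(prop-2-en-1-yl)-2,3-dihydro-1-benzofuran-2-yl}-4,4,5,5-tetramethyl-1,3,2-dioxaborolane (aryl trans to allyl, boron cis to allyl), via 2-lithiobenzofuran 11 (not isolated), via lithium boronate complex 12 (not isolated)
Conditions: 6 (1.1 equiv), n-BuLi (1.05 equiv), THF, −78 °C; 9, −78 °C to rt; then Pd2(dba)3 (2.5 mol%), H8-BINAP (6 mol%, whichever antipode gives the (2S,3S) product), 10, THF, rt
Reagents that add atoms: none
Why: Proposed new method: C2–H of 6, α to O1, is the most acidic position, so n-BuLi gives 11, which adds to the empty orbital of boron in 9 to form the tetracoordinate boronate 12, in which the C2=C3 enol ether is pushed further by the anionic boron and C3 is the nucleophilic site. Zerovalent palladium bearing H8-BINAP ionises 10 to a cationic allyl complex of divalent palladium, which C3 attacks in an outer-sphere step while the aryl group shifts from boron to C2 on the opposite face (1,2-metallate shift anti-periplanar to the forming C3–C bond), releasing LiOAc and zerovalent palladium. The closest known reaction type is the enantioselective palladium-catalysed three-component coupling of 2-lithiated indoles, boronic esters and allylic acetates to trans-2-boryl-3-allylindolines; the oxygen heterocycle and the electron-rich aryl migrating group are the untested parts. No ring is closed; the furan ring loses its aromaticity and ring A is untouched. C3 is set by the chiral bisphosphine on the allyl–palladium electrophile, which selects one enantiotopic face of the flat boronate; C2 is set relative to C3 by the anti course of the shift, so aryl ends trans to allyl and boron cis to it. The step needs C3-allylation to outrun transfer of the benzofuranyl group to palladium and needs the aryl group, not a pinacol oxygen, to migrate; the enol-ether polarisation by O1 and the high migratory aptitude of an electron-rich aryl group should secure both, and the acetal and ethers are inert to every reagent present.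

Step 7
Reactants: 13 2-{(2S,3S)-5-(dimethoxymethyl)-2-[3,5-dimethoxy-4-(methoxymethoxy)phenyl]-7-methoxy-3-(prop-2-en-1-yl)-2,3-dihydro-1-benzofuran-2-yl}-4,4,5,5-tetramethyl-1,3,2-dioxaborolane
Product: 14 (2S,3S)-5-(dimethoxymethyl)-2-[3,5-dimethoxy-4-(methoxymethoxy)phenyl]-7-methoxy-3-(prop-2-en-1-yl)-2,3-dihydro-1-benzofuran (trans)
Conditions: Bu4NF·3H2O, toluene, 45 °C
Reagents that add atoms: none
Why: Stereoretentive protodeboronation of a tertiary benzylic boronic ester: fluoride adds to boron and the C–B bond is protonated by the water of hydration from the front side, the negative charge at C2 being stabilised by the aryl group and inductively by O1; hydrogen takes the place of boron cis to the allyl group, so aryl and allyl stay trans.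

Step 8
Reactants: 14 (2S,3S)-5-(dimethoxymethyl)-2-[3,5-dimethoxy-4-(methoxymethoxy)phenyl]-7-methoxy-3-(prop-2-en-1-yl)-2,3-dihydro-1-benzofuran
Product: 15 (2S,3S)-5-(dimethoxymethyl)-2-[3,5-dimethoxy-4-(methoxymethoxy)phenyl]-7-methoxy-3-[(1E)-prop-1-en-1-yl]-2,3-dihydro-1-benzofuran
Conditions: RuHCl(CO)(PPh3)3 (5 mol%), toluene, 80 °C
Reagents that add atoms: none
Why: Metal hydride-catalysed alkene isomerisation (hydrometalation and β-hydride elimination) moves the terminal double bond one position to the more stable (E)-disubstituted alkene; a second shift would need a hindered secondary alkylruthenium next to C3, and the reaction is stopped at full conversion of 14, so C3 is untouched.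

Step 9
Reactants: 15 (2S,3S)-5-(dimethoxymethyl)-2-[3,5-dimethoxy-4-(methoxymethoxy)phenyl]-7-methoxy-3-[(1E)-prop-1-en-1-yl]-2,3-dihydro-1-benzofuran
Product: 17 [(2S,3R)-5-(dimethoxymethyl)-2-[3,5-dimethoxy-4-(methoxymethoxy)phenyl]-7-methoxy-2,3-dihydro-1-benzofuran-3-yl]methanol, via C3 aldehyde 16 (not isolated)
Conditions: O3, CH2Cl2/MeOH, NaHCO3, Sudan Red 7B, −78 °C; then NaBH4, −78 to 0 °C
Reagents that add atoms: ozone, [O-][O+]=O
Why: Ozonolysis cleaves the propenyl double bond, which reacts far faster than the arenes at −78 °C (the dye marks the end point); NaBH4 added to the cold mixture reduces the peroxidic intermediates and aldehyde 16 at once, so the C3 aldehyde, which could enolise or expel O1, is never isolated and C3 is retained (the descriptor changes to R only through the priority rules).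

Step 10
Reactants: 17 [(2S,3R)-5-(dimethoxymethyl)-2-[3,5-dimethoxy-4-(methoxymethoxy)phenyl]-7-methoxy-2,3-dihydro-1-benzofuran-3-yl]methanol
Product: 18 (2S,3R)-2-(4-hydroxy-3,5-dimethoxyphenyl)-3-(hydroxymethyl)-7-methoxy-2,3-dihydro-1-benzofuran-5-carbaldehyde
Conditions: 2 M aq. HCl, THF, 40 °C
Reagents that add atoms: water, O
Why: Acid hydrolysis of the dimethyl acetal and of the phenolic methoxymethyl acetal in one operation; if the C2–O1 bond ionises to the ring-B stabilised cation it recloses to the thermodynamically preferred trans ring under the control of C3, which is not affected.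

Step 11
Reactants: 18 (2S,3R)-2-(4-hydroxy-3,5-dimethoxyphenyl)-3-(hydroxymethyl)-7-methoxy-2,3-dihydro-1-benzofuran-5-carbaldehyde
Product: 20 (2E)-3-[(2S,3R)-2-(4-hydroxy-3,5-dimethoxyphenyl)-3-(hydroxymethyl)-7-methoxy-2,3-dihydro-1-benzofuran-5-yl]prop-2-enoic acid, via arylidenemalonic acid 19 (not isolated)
Conditions: malonic acid, pyridine, piperidine (cat.), 80 °C
Reagents that add atoms: malonic acid, OC(=O)CC(=O)O
Why: Knoevenagel–Doebner condensation: amine-catalysed condensation with malonic acid gives 19, which decarboxylates in hot pyridine to the (E)-acrylic acid; the phenol and the primary alcohol need no protection and the medium is buffered by the excess diacid.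

## Compound list

1 | 5-iodovanillin (4-hydroxy-3-iodo-5-methoxybenzaldehyde) | COc1cc(C=O)cc(I)c1O | starting material
2 | trimethylsilylacetylene | C#C[Si](C)(C)C | starting material
3 | 4-hydroxy-3-methoxy-5-[(trimethylsilyl)ethynyl]benzaldehyde | COc1cc(C=O)cc(C#C[Si](C)(C)C)c1O | intermediate
4 | 7-methoxy-2-(trimethylsilyl)-1-benzofuran-5-carbaldehyde | COc1cc(C=O)cc2cc([Si](C)(C)C)oc12 | intermediate
5 | 7-methoxy-1-benzofuran-5-carbaldehyde | COc1cc(C=O)cc2ccoc12 | intermediate
6 | 5-(dimethoxymethyl)-7-methoxy-1-benzofuran | COc1cc(C(OC)OC)cc2ccoc12 | intermediate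
7 | 4-bromo-2,6-dimethoxyphenol | COc1cc(Br)cc(OC)c1O | starting material
8 | 5-bromo-1,3-dimethoxy-2-(methoxymethoxy)benzene | COCOc1c(OC)cc(Br)cc1OC | intermediate
9 | 2-[3,5-dimethoxy-4-(methoxymethoxy)phenyl]-4,4,5,5-tetramethyl-1,3,2-dioxaborolane | COCOc1c(OC)cc(cc1OC)B1OC(C)(C)C(C)(C)O1 | intermediate
10 | allyl acetate (prop-2-en-1-yl acetate) | CC(=O)OCC=C | starting material
11 | [5-(dimethoxymethyl)-7-methoxy-1-benzofuran-2-yl]lithium | COc1cc(C(OC)OC)cc2cc([Li])oc12 | intermediate
12 | lithium [5-(dimethoxymethyl)-7-methoxy-1-benzofuran-2-yl][3,5-dimethoxy-4-(methoxymethoxy)phenyl](pinacolato)borate | [Li+].COCOc1c(OC)cc(cc1OC)[B-]1(OC(C)(C)C(C)(C)O1)c1cc2cc(C(OC)OC)cc(OC)c2o1 | intermediate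
13 | 2-{(2S,3S)-5-(dimethoxymethyl)-2-[3,5-dimethoxy-4-(methoxymethoxy)phenyl]-7-methoxy-3-(prop-2-en-1-yl)-2,3-dihydro-1-benzofuran-2-yl}-4,4,5,5-tetramethyl-1,3,2-dioxaborolane | COc1cc([C@@]2(B4OC(C)(C)C(C)(C)O4)Oc3c(OC)cc(C(OC)OC)cc3[C@@H]2CC=C)cc(OC)c1OCOC | intermediate
14 | (2S,3S)-5-(dimethoxymethyl)-2-[3,5-dimethoxy-4-(methoxymethoxy)phenyl]-7-methoxy-3-(prop-2-en-1-yl)-2,3-dihydro-1-benzofuran | COc1cc([C@H]2Oc3c(OC)cc(C(OC)OC)cc3[C@@H]2CC=C)cc(OC)c1OCOC | intermediate
15 | (2S,3S)-5-(dimethoxymethyl)-2-[3,5-dimethoxy-4-(methoxymethoxy)phenyl]-7-methoxy-3-[(1E)-prop-1-en-1-yl]-2,3-dihydro-1-benzofuran | COc1cc([C@H]2Oc3c(OC)cc(C(OC)OC)cc3[C@@H]2/C=C/C)cc(OC)c1OCOC | intermediate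
16 | (2S,3S)-5-(dimethoxymethyl)-2-[3,5-dimethoxy-4-(methoxymethoxy)phenyl]-7-methoxy-2,3-dihydro-1-benzofuran-3-carbaldehyde | COc1cc([C@H]2Oc3c(OC)cc(C(OC)OC)cc3[C@@H]2C=O)cc(OC)c1OCOC | intermediate
17 | [(2S,3R)-5-(dimethoxymethyl)-2-[3,5-dimethoxy-4-(methoxymethoxy)phenyl]-7-methoxy-2,3-dihydro-1-benzofuran-3-yl]methanol | COc1cc([C@H]2Oc3c(OC)cc(C(OC)OC)cc3[C@@H]2CO)cc(OC)c1OCOC | intermediate
18 | (2S,3R)-2-(4-hydroxy-3,5-dimethoxyphenyl)-3-(hydroxymethyl)-7-methoxy-2,3-dihydro-1-benzofuran-5-carbaldehyde | COc1cc([C@H]2Oc3c(OC)cc(C=O)cc3[C@@H]2CO)cc(OC)c1O | intermediate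
19 | 2-{[(2S,3R)-2-(4-hydroxy-3,5-dimethoxyphenyl)-3-(hydroxymethyl)-7-methoxy-2,3-dihydro-1-benzofuran-5-yl]methylidene}propanedioic acid | COc1cc([C@H]2Oc3c(OC)cc(C=C(C(=O)O)C(=O)O)cc3[C@@H]2CO)cc(OC)c1O | intermediate
20 | (2E)-3-[(2S,3R)-2-(4-hydroxy-3,5-dimethoxyphenyl)-3-(hydroxymethyl)-7-methoxy-2,3-dihydro-1-benzofuran-5-yl]prop-2-enoic acid | COc1cc([C@H]2Oc3c(OC)cc(/C=C/C(=O)O)cc3[C@@H]2CO)cc(OC)c1O | target

## Step count and least certain steps

Total: 11 steps. Longest linear sequence: 9 steps (from 1 through steps 1–3 and 6–11); the arm from 7 adds steps 4 and 5.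

**Step 6 (key step).**
- **What may go wrong:** transfer of the benzofuranyl group from boron to palladium with allylation at C2 in place of attack at C3, because an oxygen heterocycle is a weaker donor than an N-alkylindole. Face selection at C3 may also be poor with a ligand developed for another heterocycle, and boronate formation may be slow with the hindered, electron-rich aryl boronic ester.
- **Fallback (known chemistry, different bond set):** an intramolecular carbenoid C–H insertion that sets out from 1 and 8 and returns at 17. Bromine–lithium exchange on 8 (n-BuLi) and trapping with paraformaldehyde give [3,5-dimethoxy-4-(methoxymethoxy)phenyl]methanol F1. Mitsunobu etherification of 1 with F1 (PPh3, DIAD) gives the aryl benzyl ether F2, and acetalisation as in step 3 gives the iodoarene acetal F3. Coupling of F3 with ethyl diazoacetate under Pd(PPh3)4, Ag2CO3 and Et3N gives the aryldiazoacetate F4. The divalent rhodium carboxylate Rh2(R-PTTL)4 (or its enantiomer, whichever gives 2S) inserts the carbene into the benzylic ether C–H bond, closing the ring to the cis ester F5. NaOEt in EtOH epimerises C3 to the trans ester F6, and LiAlH4 reduces F6 to 17.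

**Step 7.**
- **What may go wrong:** loss of stereochemical fidelity at C2 if the C–B bond cleaves through a free, planar benzylic intermediate, or sluggish cleavage because the electron-rich aryl group stabilises negative charge poorly.
- **Fallback (thermodynamic control of C2 by C3 in place of stereospecific substitution):** it sets out from 13 and returns at 18. PhLi converts 13 into the phenyl boronate complex F7. Photoredox protodeboronation ([Ir(ppy)2(dtbbpy)]PF6, PhSH, blue light) passes through the planar C2 radical, and hydrogen transfer anti to the allyl group should favour the cis C2 epimer of 14, F8. F8, alone or mixed with 14, is taken through step 8 to the cis propenyl compound F9 and through step 9, by way of the cis aldehyde F10 (not isolated), to the cis alcohol F11. Under the acid of step 10 the ring-B phenol is freed, the C2–O1 bond opens reversibly and recloses trans, and the material converges on 18. If equilibration is slow, brief exposure to CF3CO2H in CH2Cl2 completes it.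

**Step 8.**
- **What may go wrong:** migration of the double bond beyond one position into conjugation with ring A, which would erase C3, or stalling before full conversion.
- **Fallback (two oxidative cleavages in place of an alkene shift):** it sets out from 14 and returns at 17. Ozonolysis of 14 with PPh3 work-up gives the homologous aldehyde F12. TMSCl and Et3N in DMF give its silyl enol ether F13 as an E/Z mixture. Ozonolysis of F13 with NaBH4 work-up, as in step 9, removes the extra carbon and gives 17.

**Step 11.**
- **What may go wrong:** opening of the C2–O1 bond from the ring-B phenoxide in hot amine to a quinone methide that adds piperidine or malonate, or incomplete decarboxylation.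
- **Fallback (neutral olefination, then hydrolysis):** it sets out from 18 and returns at 20. Wittig reaction of 18 with Ph3P=CHCO2Et in toluene gives the ethyl (E)-acrylate F14, and LiOH in THF/H2O at rt hydrolyses F14 to 20.

## Further compounds

F1 | step 6 | [3,5-dimethoxy-4-(methoxymethoxy)phenyl]methanol | COCOc1c(OC)cc(CO)cc1OC
F2 | step 6 | 4-{[3,5-dimethoxy-4-(methoxymethoxy)phenyl]methoxy}-3-iodo-5-methoxybenzaldehyde | COCOc1c(OC)cc(COc2c(I)cc(C=O)cc2OC)cc1OC
F3 | step 6 | 5-(dimethoxymethyl)-2-{[3,5-dimethoxy-4-(methoxymethoxy)phenyl]methoxy}-1-iodo-3-methoxybenzene | COCOc1c(OC)cc(COc2c(I)cc(C(OC)OC)cc2OC)cc1OC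
F4 | step 6 | ethyl 2-diazo-2-[5-(dimethoxymethyl)-2-{[3,5-dimethoxy-4-(methoxymethoxy)phenyl]methoxy}-3-methoxyphenyl]acetate | CCOC(=O)C(=[N+]=[N-])c1cc(C(OC)OC)cc(OC)c1OCc1cc(OC)c(OCOC)c(OC)c1
F5 | step 6 | ethyl (2S,3R)-5-(dimethoxymethyl)-2-[3,5-dimethoxy-4-(methoxymethoxy)phenyl]-7-methoxy-2,3-dihydro-1-benzofuran-3-carboxylate (cis) | COCOc1c(OC)cc([C@H]2Oc3c(OC)cc(C(OC)OC)cc3[C@H]2C(=O)OCC)cc1OC
F6 | step 6 | ethyl (2S,3S)-5-(dimethoxymethyl)-2-[3,5-dimethoxy-4-(methoxymethoxy)phenyl]-7-methoxy-2,3-dihydro-1-benzofuran-3-carboxylate (trans) | COCOc1c(OC)cc([C@H]2Oc3c(OC)cc(C(OC)OC)cc3[C@@H]2C(=O)OCC)cc1OC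
F7 | step 7 | lithium {(2S,3S)-5-(dimethoxymethyl)-2-[3,5-dimethoxy-4-(methoxymethoxy)phenyl]-7-methoxy-3-(prop-2-en-1-yl)-2,3-dihydro-1-benzofuran-2-yl}(phenyl)(pinacolato)borate | [Li+].COc1cc([C@@]2([B-]4(c5ccccc5)OC(C)(C)C(C)(C)O4)Oc3c(OC)cc(C(OC)OC)cc3[C@@H]2CC=C)cc(OC)c1OCOC
F8 | step 7 | (2R,3S)-5-(dimethoxymethyl)-2-[3,5-dimethoxy-4-(methoxymethoxy)phenyl]-7-methoxy-3-(prop-2-en-1-yl)-2,3-dihydro-1-benzofuran (cis) | COc1cc([C@@H]2Oc3c(OC)cc(C(OC)OC)cc3[C@@H]2CC=C)cc(OC)c1OCOC
F9 | step 7 | (2R,3S)-5-(dimethoxymethyl)-2-[3,5-dimethoxy-4-(methoxymethoxy)phenyl]-7-methoxy-3-[(1E)-prop-1-en-1-yl]-2,3-dihydro-1-benzofuran (cis) | COc1cc([C@@H]2Oc3c(OC)cc(C(OC)OC)cc3[C@@H]2/C=C/C)cc(OC)c1OCOC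
F10 | step 7 | (2R,3S)-5-(dimethoxymethyl)-2-[3,5-dimethoxy-4-(methoxymethoxy)phenyl]-7-methoxy-2,3-dihydro-1-benzofuran-3-carbaldehyde (cis) | COc1cc([C@@H]2Oc3c(OC)cc(C(OC)OC)cc3[C@@H]2C=O)cc(OC)c1OCOC
F11 | step 7 | [(2R,3R)-5-(dimethoxymethyl)-2-[3,5-dimethoxy-4-(methoxymethoxy)phenyl]-7-methoxy-2,3-dihydro-1-benzofuran-3-yl]methanol (cis) | COc1cc([C@@H]2Oc3c(OC)cc(C(OC)OC)cc3[C@@H]2CO)cc(OC)c1OCOC
F12 | step 8 | 2-[(2S,3S)-5-(dimethoxymethyl)-2-[3,5-dimethoxy-4-(methoxymethoxy)phenyl]-7-methoxy-2,3-dihydro-1-benzofuran-3-yl]acetaldehyde | COc1cc([C@H]2Oc3c(OC)cc(C(OC)OC)cc3[C@@H]2CC=O)cc(OC)c1OCOC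
F13 | step 8 | ({2-[(2S,3S)-5-(dimethoxymethyl)-2-[3,5-dimethoxy-4-(methoxymethoxy)phenyl]-7-methoxy-2,3-dihydro-1-benzofuran-3-yl]ethenyl}oxy)trimethylsilane (E/Z mixture) | COc1cc([C@H]2Oc3c(OC)cc(C(OC)OC)cc3[C@@H]2C=CO[Si](C)(C)C)cc(OC)c1OCOC
F14 | step 11 | ethyl (2E)-3-[(2S,3R)-2-(4-hydroxy-3,5-dimethoxyphenyl)-3-(hydroxymethyl)-7-methoxy-2,3-dihydro-1-benzofuran-5-yl]prop-2-enoate | COc1cc([C@H]2Oc3c(OC)cc(/C=C/C(=O)OCC)cc3[C@@H]2CO)cc(OC)c1O
A1 | alternative 1 | methyl (2E)-3-[(2S,3R)-2-(4-hydroxy-3,5-dimethoxyphenyl)-3-(hydroxymethyl)-7-methoxy-2,3-dihydro-1-benzofuran-5-yl]prop-2-enoate | COc1cc([C@H]2Oc3c(OC)cc(/C=C/C(=O)OC)cc3[C@@H]2CO)cc(OC)c1O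
A2 | alternative 1 | methyl (2E)-3-{4-hydroxy-3-[(2R)-1-hydroxy-3-(4-hydroxy-3,5-dimethoxyphenyl)propan-2-yl]-5-methoxyphenyl}prop-2-enoate | COc1cc(C[C@@H](CO)c2cc(/C=C/C(=O)OC)cc(OC)c2O)cc(OC)c1O
A3 | alternative 2 | ethyl exo-5-bromo-3-methoxy-1a,6b-dihydro-1H-cyclopropa[b][1]benzofuran-1-carboxylate (single enantiomer) | CCOC(=O)[C@H]1[C@@H]2Oc3c(OC)cc(Br)cc3[C@H]12
A4 | alternative 2 | 5-bromo-7-methoxy-1-benzofuran | COc1cc(Br)cc2ccoc12
A5 | alternative 2 | ethyl diazoacetate | CCOC(=O)C=[N+]=[N-]
A6 | alternative 3 | methyl (2S,3S)-5-bromo-2-[3,5-dimethoxy-4-(pivaloyloxy)phenyl]-7-methoxy-2,3-dihydro-1-benzofuran-3-carboxylate (trans) | COc1cc([C@H]2Oc3c(OC)cc(Br)cc3[C@@H]2C(=O)OC)cc(OC)c1OC(=O)C(C)(C)C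
A7 | alternative 3 | (2S)-6-bromo-2-[3,5-dimethoxy-4-(pivaloyloxy)phenyl]-8-methoxy-2,3-dihydro-4H-chromen-4-one | COc1cc([C@@H]2CC(=O)c3cc(Br)cc(OC)c3O2)cc(OC)c1OC(=O)C(C)(C)C
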